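All runs were generated by integration with constants of no real substance, noise included.

Oak, the earlier run with twice alder's added ligand, was still climbing at its last reading, 25.8% at 6.00 min. Alder, the flask we must judge, is a kinetic resolution: single-handed free catalyst and partner turn a racemate into left-handed product.

common to all: left-handed substrate 31 mM; right-handed substrate 31 mM; free catalyst 5 mol%

| run | partner | added ligand | remark | time |
|---|---|---|---|---|
| alder | 1.5 equiv | 7.7 mM | the very flask that is asked about, followed so far |  |
| oak | 1.5 equiv | 15 mM | run made earlier |  |
| flask | 1.50 equiv | 7.7 mM |  | 80 min |

| run | time / min | left-handed product / % |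
|---|---|---|
| alder | 4.00 | 24.5 |
| alder | 12.0 | 32.8 |
| alder | 25.0 | 36.0 |
| alder | 40.0 | 35.4 |
| alder | 50.0 | 35.0 |
| alder | 60.0 | 35.3 |
| oak | 0.417 | 4.1 |
| oak | 1.33 | 9.0 |
| oak | 2.00 | 13.1 |
| oak | 3.00 | 17.1 |
| oak | 5.00 | 23.3 |
| oak | 6.00 | 25.8 |

(each reading ± 0.5 percentage points)

- free catalyst is single-handed; left-handed substrate and right-handed substrate are mirror images of each other, charged as a racemate, each of them at the stated concentration
- what is taken out of left-handed product is counted as made
- additions bring no volume worth counting

- Sunday's: change nothing and wait 80 min more
- Monday's: at 80 min add partner, 100% of the amount charged, then wait 80 min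
- Tuesday's: at 80 min take out 90% of the left-handed product then present, then wait 80 min
- Thursday's: at 80 min add free catalyst, 50.0% of the amount charged, then wait 80 min

* left-handed product, in percent of the left-handed substrate and right-handed substrate together first charged, at 80 min
* the remedy with the largest gain of left-handed product, or "none" below 2 percentage points (Sunday's / Monday's / Tuesday's / Thursday's / none)
* left-handed product present, with what was taken out counted in, in percent of the left-handed substrate and right-handed substrate together first charged, after Tuesday's
* left-handed product present, with what was taken out counted in, in percent of the left-handed substrate and right-handed substrate together first charged, after Thursday's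

Alder looks contradictory. It made 24.5% in 4.00 min, and that first-order pace, if held, gives 49.3% by 25.0 min. Yet alder reads 36.0% there and stays flat to 60.0 min, with partner charged at 1.50 equiv.

We take the last three readings as a plateau of 35.2%, which by difference leaves 14.8% of left-handed substrate and gives 1.22 for the catalyst dose: the logarithm of c(left-handed substrate) at the start over c(left-handed substrate) at the plateau, the reach of one charge of catalyst before it dies. The first reading has used 0.673 of that dose. If the dose is spent exponentially, the catalyst lifetime is 4.98 min, so 80 min is 16.1 lifetimes.

Our reckoning therefore puts alder at 35.2% at 80 min. Waiting, partner and removal add no catalyst, and the lifetime is far shorter than the time already gone, so we expect no gain from them. Taking the dose as proportional to catalyst charge, Thursday's raises it to 1.83 and gives 42.0%, a gain of 6.8 percentage points.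

The forecast puts alder at 35.4% at 80 min, above our 35.2%, and reads the run as “a dying catalyst, not an equilibrium”. It names Thursday's, with 35.4% after Tuesday's and 42% after Thursday's.

The flask gives 35.6% at 80 min and 35.6% after Tuesday's, and Thursday's is best, gaining 9.9 points to reach 45.4%, which is 3.4 points above our figure.

    free catalyst → spent catalyst (k = 0.0324 /s)
    partner + catalyst intermediate B → free catalyst + right-handed product (k = 0.0579 /M/s)
    free catalyst + right-handed substrate ⇌ catalyst intermediate B (K = 72.3 /M, k = 736 /M/s)
    free catalyst + left-handed substrate ⇌ catalyst intermediate A (K = 179 /M, k = 410 /M/s)
    free catalyst + added ligand ⇌ idle complex, settled at all times (K = 550 /M)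
    left-handed substrate ⇌ right-handed substrate (k = 5.75 × 10⁻⁴ /s)
    partner + catalyst intermediate A → free catalyst + left-handed product (k = 4.20 /M/s)

By 8.00 min, 77.9% of the catalyst is spent catalyst, a time shorter than the 20 min half-life of left-handed substrate by its forward passing into right-handed substrate alone. At 80.0 min the flask holds 32.0% left-handed substrate and 32.2% right-handed substrate, against the 14.8% we counted by difference. The neighbour flask charged at 12 mol% of free catalyst has a dose of 2.93, which reckons to 47.3%, and it stands at 48.0%.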